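**Retrosynthetic overview**
1. The target is the protected lactone 33 after desilylation and hydrogenolysis. In the precursor, the lactone O–CH2 carbon is carried as a menthyl acetal stereocentre and the ring-B benzylic CH2 as a 1,3-dithiane.
2. Key disconnection: both benzylic bonds on the γ-lactone, C3(α)–CH2(ring A) and C4(β)–C(ring B), are made in one pot from three components, lithiated aryl dithiane 27, butenolide 26 and benzylic bromide 25. The enabling feature is the lactone itself: its C2 carbonyl conjugated to a C3=C4 double bond makes C4 electrophilic and turns C3 into an enolate carbon, while the C5 acetal directs the face.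
3. Both 8–5' units (the closed 2-aryl-2,3-dihydrobenzofuran on ring A and the open 1-aryl-2-arylpropane-1,3-diol on ring B) come from one N-arylacetyl oxazolidinone 10 and O-benzylvanillin 11, by switching the enolisation metal: boron gives the syn aldol, magnesium the anti aldol.
4. Imide 10 comes from 5-bromovanillin by dithiane formation, PMB protection, palladium-catalysed zinc-enolate arylation and acylation of the auxiliary.
5. Ring order: aromatic rings are purchased; the dihydrofuran ring of the benzofuran closes in step 11; the lactone ring enters intact as butenolide 26 and is re-closed as the final γ-lactone in step 17.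

Key step: step 15

Assumption: (5R)-5-[(1R,2S,5R)-menthyloxy]furan-2(5H)-one (26) is taken as a purchasable chiral building block.

Abbreviations: TBS = tert-butyldimethylsilyl, PMB = 4-methoxybenzyl, Bn = benzyl. Ring A is the benzo ring of the dihydrobenzofuran; ring B is the aryl ring that carries the open diol chain.

Step 1
Reactants: 1 5-bromovanillin (3-bromo-4-hydroxy-5-methoxybenzaldehyde)
Product: 2 2-(3-bromo-4-hydroxy-5-methoxyphenyl)-1,3-dithiane
Conditions: HS(CH2)3SH (1.1 equiv), BF3·OEt2 (cat.), CH2Cl2, 0 °C → rt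
Reagents that add atoms: propane-1,3-dithiol, SCCCS
Why: Lewis-acid-catalysed dithioacetalisation of the aryl aldehyde should be clean on the free phenol and installs the group that later serves as the lithiable benzylic carbon of ring B and as an acid-stable aldehyde mask for ring A.

Step 2
Reactants: 2 2-(3-bromo-4-hydroxy-5-methoxyphenyl)-1,3-dithiane
Product: 3 2-{3-bromo-5-methoxy-4-[(4-methoxybenzyl)oxy]phenyl}-1,3-dithiane
Conditions: 4-MeOC6H4CH2Cl, K2CO3, DMF, 60 °C
Reagents that add atoms: 4-methoxybenzyl chloride, COc1ccc(CCl)cc1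
Why: Williamson ether synthesis on the phenoxide; the PMB ether is chosen because it is cleaved by dilute acid (step 11) and also by hydrogenolysis (step 19) while being inert to base, hydride and organolithium reagents.

Step 3
Reactants: 3 2-{3-bromo-5-methoxy-4-[(4-methoxybenzyl)oxy]phenyl}-1,3-dithiane; 4 ethyl bromoacetate
Product: 6 ethyl 2-{5-(1,3-dithian-2-yl)-3-methoxy-2-[(4-methoxybenzyl)oxy]phenyl}acetate, via Reformatsky zinc reagent 5 (not isolated)
Conditions: 4, Zn dust (Me3SiCl-activated), THF, 40 °C; then 3, Pd(dba)2 (3 mol %), XPhos (6 mol %), THF, 60 °C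
Reagents that add atoms: none
Why: Negishi-type α-arylation of a Reformatsky zinc enolate with the aryl bromide on zerovalent palladium forms the aryl–CH2 bond under essentially neutral conditions, so the acidic dithiane C–H is not touched.

Step 4
Reactants: 6 ethyl 2-{5-(1,3-dithian-2-yl)-3-methoxy-2-[(4-methoxybenzyl)oxy]phenyl}acetate
Product: 7 2-{5-(1,3-dithian-2-yl)-3-methoxy-2-[(4-methoxybenzyl)oxy]phenyl}acetic acid
Conditions: LiOH·H2O, THF/MeOH/H2O, rt; then 1 M HCl to pH 3, 0 °C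
Reagents that add atoms: lithium hydroxide, [Li+].[OH-]
Why: Ester saponification; the dithiane and both aryl ethers are stable to base and to brief cold dilute acid.

Step 5
Reactants: 7 2-{5-(1,3-dithian-2-yl)-3-methoxy-2-[(4-methoxybenzyl)oxy]phenyl}acetic acid; 8 (S)-4-benzyl-1,3-oxazolidin-2-one
Product: 10 (4S)-4-benzyl-3-(2-{5-(1,3-dithian-2-yl)-3-methoxy-2-[(4-methoxybenzyl)oxy]phenyl}acetyl)-1,3-oxazolidin-2-one, via mixed pivalic anhydride 9 (not isolated)
Conditions: t-BuCOCl, Et3N, THF, −20 °C; then 8, LiCl, −20 °C → rt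
Reagents that add atoms: none
Why: N-acylation of the oxazolidinone auxiliary through the mixed anhydride with LiCl/Et3N activation avoids any organolithium base in the presence of the dithiane.

Step 6
Reactants: 10 (4S)-4-benzyl-3-(arylacetyl)oxazolidinone; 11 4-(benzyloxy)-3-methoxybenzaldehyde
Product: 13 anti-aldol (4S)-4-benzyl-3-[(2R,3S)-3-[4-(benzyloxy)-3-methoxyphenyl]-2-{5-(1,3-dithian-2-yl)-3-methoxy-2-[(4-methoxybenzyl)oxy]phenyl}-3-hydroxypropanoyl]-1,3-oxazolidin-2-one, via trimethylsilyl ether 12 (not isolated)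
Conditions: MgCl2 (0.2 equiv), Et3N (2 equiv), Me3SiCl (1.5 equiv), EtOAc, 23 °C; then 0.5 M HCl, THF, 0 °C
Reagents that add atoms: none
Why: Magnesium-halide-catalysed direct anti-aldol of an N-acyloxazolidinone with a non-enolisable aromatic aldehyde (soft enolisation, turnover by O-silylation): the aldehyde should add to the magnesium-chelated Z-enolate on the face away from the auxiliary benzyl group through a boat-like transition state, setting C2 as R and the carbinol C3 as S (anti).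

Step 7
Reactants: 13 anti-aldol imide
Product: 14 (1S,2S)-1-[4-(benzyloxy)-3-methoxyphenyl]-2-{5-(1,3-dithian-2-yl)-3-methoxy-2-[(4-methoxybenzyl)oxy]phenyl}propane-1,3-diol
Conditions: LiBH4, MeOH (1 equiv), THF, 0 °C
Reagents that add atoms: none
Why: Reductive cleavage of the N-acyl oxazolidinone with LiBH4 gives the primary alcohol without touching the two stereocentres and returns the auxiliary.

Step 8
Reactants: 14 (1S,2S)-diol
Product: 15 bis-TBS ether of 14, 2-{3-[(1S,2S)-1-[4-(benzyloxy)-3-methoxyphenyl]-1,3-bis(TBS-oxy)propan-2-yl]-5-methoxy-4-[(4-methoxybenzyl)oxy]phenyl}-1,3-dithiane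
Conditions: t-BuMe2SiOTf (2.5 equiv), 2,6-lutidine, CH2Cl2, −78 → 0 °C
Reagents that add atoms: tert-butyldimethylsilyl triflate, CC(C)(C)[Si](C)(C)OS(=O)(=O)C(F)(F)F
Why: Silylation with the silyl triflate protects the hindered benzylic and the primary alcohol as base-stable ethers, leaving the dithiane C–H as the only acidic site for step 15.

Step 9
Reactants: 10 (4S)-4-benzyl-3-(arylacetyl)oxazolidinone; 11 4-(benzyloxy)-3-methoxybenzaldehyde
Product: 18 syn-aldol (4S)-4-benzyl-3-[(2S,3S)-3-[4-(benzyloxy)-3-methoxyphenyl]-2-{5-(1,3-dithian-2-yl)-3-methoxy-2-[(4-methoxybenzyl)oxy]phenyl}-3-hydroxypropanoyl]-1,3-oxazolidin-2-one, via dibutylboron Z-enolate 16 (not isolated), via boron aldolate 17 (not isolated)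
Conditions: Bu2BOTf, i-Pr2NEt, CH2Cl2, −78 → 0 °C; 11, −78 → 0 °C; pH 7 buffer/MeOH (hydrolytic work-up, no peroxide)
Reagents that add atoms: none
Why: Evans syn-aldol through the Z-boron enolate and a chair Zimmerman–Traxler transition state on the non-chelated enolate face sets the aryl-bearing carbon (2S) in the sense needed for C3 of the dihydrobenzofuran, opposite to step 6, while the carbinol centre is re-set in step 11 and the peroxide-free work-up spares the dithiane.

Step 10
Reactants: 18 syn-aldol imide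
Product: 19 (1S,2R)-1-[4-(benzyloxy)-3-methoxyphenyl]-2-{5-(1,3-dithian-2-yl)-3-methoxy-2-[(4-methoxybenzyl)oxy]phenyl}propane-1,3-diol
Conditions: LiBH4, MeOH (1 equiv), THF, 0 °C
Reagents that add atoms: none
Why: LiBH4 reductive removal of the auxiliary as in step 7, with both stereocentres untouched.

Step 11
Reactants: 19 (1S,2R)-diol
Product: 21 [(2S,3R)-2-[4-(benzyloxy)-3-methoxyphenyl]-5-(1,3-dithian-2-yl)-7-methoxy-2,3-dihydro-1-benzofuran-3-yl]methanol, via free phenol 20 (not isolated)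
Conditions: CF3CO2H (10% v/v), anisole (5 equiv), CH2Cl2, 0 °C; then NaHCO3, MeOH
Reagents that add atoms: none
Why: Dilute acid cleaves the aryl PMB ether (cation scavenged by anisole) and ionises the electron-rich benzylic alcohol, so the liberated phenol closes the five-membered ring in a reversible SN1 etherification that should settle on the thermodynamically favoured 2,3-trans dihydrobenzofuran, with C3 (R, from the aldol) dictating C2 (S).

Step 12
Reactants: 21 dihydrobenzofuran alcohol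
Product: 22 TBS ether of 21, 2-[(2S,3R)-2-[4-(benzyloxy)-3-methoxyphenyl]-3-(TBS-oxymethyl)-7-methoxy-2,3-dihydro-1-benzofuran-5-yl]-1,3-dithiane
Conditions: t-BuMe2SiCl, imidazole, DMF, rt
Reagents that add atoms: tert-butyldimethylsilyl chloride, CC(C)(C)[Si](C)(C)Cl
Why: Standard silylation of the primary alcohol, matching the protection used on the other fragment.

Step 13
Reactants: 22 silylated dithiane
Product: 24 [(2S,3R)-2-[4-(benzyloxy)-3-methoxyphenyl]-3-(TBS-oxymethyl)-7-methoxy-2,3-dihydro-1-benzofuran-5-yl]methanol, via aldehyde 23 (not isolated)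
Conditions: MeI (excess), CaCO3, MeCN/H2O (9:1), 45 °C; then NaBH4, MeOH, 0 °C
Reagents that add atoms: water, O
Why: Alkylative hydrolysis of the dithiane (S-methylation, then attack of water) releases the aryl aldehyde, which NaBH4 reduces in the same flask to the benzylic alcohol.

Step 14
Reactants: 24 benzylic alcohol
Product: 25 (2S,3R)-2-[4-(benzyloxy)-3-methoxyphenyl]-5-(bromomethyl)-3-(TBS-oxymethyl)-7-methoxy-2,3-dihydro-1-benzofuran
Conditions: CBr4, PPh3, CH2Cl2, 0 °C; used at once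
Reagents that add atoms: carbon tetrabromide, BrC(Br)(Br)Br
Why: Appel bromination converts the primary benzylic alcohol into the bromide under neutral conditions that tolerate the silyl and benzyl ethers.

Step 15
Reactants: 15 ring-B aryl dithiane; 26 (5R)-5-[(1R,2S,5R)-menthyloxy]furan-2(5H)-one; 25 ring-A benzylic bromide
Product: 29 (3R,4R,5R)-3-(ring-A benzyl)-4-[2-(ring-B aryl)-1,3-dithian-2-yl]-5-[(1R,2S,5R)-menthyloxy]dihydrofuran-2(3H)-one, via lithiated dithiane 27 (not isolated), via lithium enolate 28 (not isolated)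
Conditions: 15, n-BuLi (1.05 equiv), THF, −78 → −30 °C; 26, −78 °C; then 25, DMPU, −78 → −20 °C; NH4Cl
Reagents that add atoms: none
Why: Deprotonation of 15 gives the 2-lithio-2-aryl-1,3-dithiane 27, a soft sulfur-stabilised carbanion that adds in 1,4-fashion to C4 of butenolide 26, and the resulting lactone lithium enolate 28 is C-alkylated at C3 by benzylic bromide 25 in an SN2 step that forms the bond between the lactone α-carbon and the ring-A benzylic CH2. The closest known reaction type is the tandem conjugate addition–enolate alkylation of 5-alkoxy-2(5H)-furanones with lithiated aryl dithianes and benzylic halides, the classical three-component entry to trans-2,3-dibenzylbutyrolactones. No ring is closed: two C–C bonds and two stereocentres are made on the preformed five-membered lactone ring. C4 is controlled by the C5 menthyloxy acetal (the nucleophile enters anti to the alkoxy group) and C3 by the new bulky C4 substituent (the electrophile enters anti to it), which should give the all-trans (3R,4R,5R) adduct. The step needs 1,4- over 1,2-addition (secured by the soft hindered dithiane anion and the activated γ-alkoxy enoate), selective deprotonation of the dithiane C–H (the only acidic C–H in 15, which has no carbonyl or free OH), and C-mono-alkylation of the enolate (secured by the reactive para-oxygenated benzylic bromide, the polar additive and low temperature).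

Step 16
Reactants: 29 three-component adduct
Product: 30 (3R,4R,5R)-3-(ring-A benzyl)-4-(ring-B benzyl)-5-[(1R,2S,5R)-menthyloxy]dihydrofuran-2(3H)-one
Conditions: Raney Ni (W-2, acetone-aged), EtOH/THF, rt
Reagents that add atoms: none
Why: Raney-nickel hydrogenolysis of the two C–S bonds (Mozingo-type desulfurisation) turns the dithiane carbon into the benzylic CH2 of ring B; room temperature and aged catalyst should leave the aryl benzyl ethers and all stereocentres untouched.

Step 17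
Reactants: 30 desulfurised lactone acetal
Product: 33 (3R,4R)-3-(ring-A benzyl)-4-(ring-B benzyl)dihydrofuran-2(3H)-one with all protecting groups in place, via aldehyde acid 31 (not isolated), via hydroxy acid 32 (not isolated)
Conditions: NaBH4, KOH, MeOH/THF/H2O, 0 °C → rt; then 1 M HCl to pH 3, 0 °C → rt
Reagents that add atoms: none
Why: Hydroxide opens the acyloxy acetal (lactone saponification, then collapse of the hemiacetal with loss of mentholate) to the aldehyde carboxylate, NaBH4 reduces the aldehyde as it forms (limiting epimerisation at its α-carbon), and mild acidification relactonises the γ-hydroxy acid to the trans-lactone with the carbonyl next to C3.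

Step 18
Reactants: 33 protected lactone
Product: 34 triol (three TBS groups removed; two Bn ethers and one PMB ether remain)
Conditions: Bu4NF (4 equiv), AcOH (4 equiv), THF, rt
Reagents that add atoms: none
Why: Buffered fluoride cleaves the three silyl ethers while all phenols are still protected, so no quinone methide can form at the benzylic carbinol and the lactone α-centre is not exposed to strong base.

Step 19
Reactants: 34 triol
Product: 35 target CNP0199264.2
Conditions: H2 (1 atm), 10% Pd/C, EtOAc/EtOH, rt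
Reagents that add atoms: none
Why: Hydrogenolysis of the two aryl benzyl ethers and the aryl PMB ether over Pd/C under neutral conditions should be much faster than cleavage of the benzylic C–OH bond or the dihydrobenzofuran C–O bond, delivering the three phenols of the target.

**Compound list**
1 | 5-bromovanillin | COc1cc(C=O)cc(Br)c1O | starting material
2 | 2-(3-bromo-4-hydroxy-5-methoxyphenyl)-1,3-dithiane | COc1cc(C2SCCCS2)cc(Br)c1O | intermediate
3 | 2-{3-bromo-5-methoxy-4-[(4-methoxybenzyl)oxy]phenyl}-1,3-dithiane | COc1cc(C2SCCCS2)cc(Br)c1OCc1ccc(OC)cc1 | intermediate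
4 | ethyl bromoacetate | CCOC(=O)CBr | starting material
5 | (2-ethoxy-2-oxoethyl)zinc bromide (formed in situ) | CCOC(=O)C[Zn]Br | intermediate
6 | ethyl 2-{5-(1,3-dithian-2-yl)-3-methoxy-2-[(4-methoxybenzyl)oxy]phenyl}acetate | CCOC(=O)Cc1cc(C2SCCCS2)cc(OC)c1OCc1ccc(OC)cc1 | intermediate
7 | 2-{5-(1,3-dithian-2-yl)-3-methoxy-2-[(4-methoxybenzyl)oxy]phenyl}acetic acid | OC(=O)Cc1cc(C2SCCCS2)cc(OC)c1OCc1ccc(OC)cc1 | intermediate
8 | (S)-4-benzyl-1,3-oxazolidin-2-one | O=C1N[C@@H](Cc2ccccc2)CO1 | starting material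
9 | mixed anhydride of 7 with pivalic acid (formed in situ) | CC(C)(C)C(=O)OC(=O)Cc1cc(C2SCCCS2)cc(OC)c1OCc1ccc(OC)cc1 | intermediate
10 | (4S)-4-benzyl-3-(2-{5-(1,3-dithian-2-yl)-3-methoxy-2-[(4-methoxybenzyl)oxy]phenyl}acetyl)-1,3-oxazolidin-2-one | O=C(Cc1cc(C2SCCCS2)cc(OC)c1OCc1ccc(OC)cc1)N1C(=O)OC[C@@H]1Cc1ccccc1 | intermediate
11 | 4-(benzyloxy)-3-methoxybenzaldehyde | COc1cc(C=O)ccc1OCc1ccccc1 | starting material
12 | O-trimethylsilyl ether of anti-aldol 13 (formed in situ) | COc1cc([C@@H](O[Si](C)(C)C)[C@H](C(=O)N2C(=O)OC[C@@H]2Cc2ccccc2)c2cc(C3SCCCS3)cc(OC)c2OCc2ccc(OC)cc2)ccc1OCc1ccccc1 | intermediate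
13 | anti-aldol, (4S)-auxiliary, (2R,3S)-3-hydroxypropanoyl chain | COc1cc([C@@H](O)[C@H](C(=O)N2C(=O)OC[C@@H]2Cc2ccccc2)c2cc(C3SCCCS3)cc(OC)c2OCc2ccc(OC)cc2)ccc1OCc1ccccc1 | intermediate
14 | (1S,2S)-1-[4-(benzyloxy)-3-methoxyphenyl]-2-{5-(1,3-dithian-2-yl)-3-methoxy-2-[(4-methoxybenzyl)oxy]phenyl}propane-1,3-diol | COc1cc([C@@H](O)[C@H](CO)c2cc(C3SCCCS3)cc(OC)c2OCc2ccc(OC)cc2)ccc1OCc1ccccc1 | intermediate
15 | bis-TBS ether of 14 (1S,2S) | COc1cc([C@@H](O[Si](C)(C)C(C)(C)C)[C@H](CO[Si](C)(C)C(C)(C)C)c2cc(C3SCCCS3)cc(OC)c2OCc2ccc(OC)cc2)ccc1OCc1ccccc1 | intermediate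
16 | dibutylboron Z-enolate of 10 (formed in situ) | CCCCB(CCCC)O/C(=C\c1cc(C2SCCCS2)cc(OC)c1OCc1ccc(OC)cc1)N1C(=O)OC[C@@H]1Cc1ccccc1 | intermediate
17 | O-dibutylboryl aldolate of 18 (formed in situ) | COc1cc([C@@H](OB(CCCC)CCCC)[C@@H](C(=O)N2C(=O)OC[C@@H]2Cc2ccccc2)c2cc(C3SCCCS3)cc(OC)c2OCc2ccc(OC)cc2)ccc1OCc1ccccc1 | intermediate
18 | syn-aldol, (4S)-auxiliary, (2S,3S)-3-hydroxypropanoyl chain | COc1cc([C@@H](O)[C@@H](C(=O)N2C(=O)OC[C@@H]2Cc2ccccc2)c2cc(C3SCCCS3)cc(OC)c2OCc2ccc(OC)cc2)ccc1OCc1ccccc1 | intermediate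
19 | (1S,2R)-1-[4-(benzyloxy)-3-methoxyphenyl]-2-{5-(1,3-dithian-2-yl)-3-methoxy-2-[(4-methoxybenzyl)oxy]phenyl}propane-1,3-diol | COc1cc([C@@H](O)[C@@H](CO)c2cc(C3SCCCS3)cc(OC)c2OCc2ccc(OC)cc2)ccc1OCc1ccccc1 | intermediate
20 | (1S,2R)-1-[4-(benzyloxy)-3-methoxyphenyl]-2-[5-(1,3-dithian-2-yl)-2-hydroxy-3-methoxyphenyl]propane-1,3-diol (formed in situ) | COc1cc([C@@H](O)[C@@H](CO)c2cc(C3SCCCS3)cc(OC)c2O)ccc1OCc1ccccc1 | intermediate
21 | [(2S,3R)-2-[4-(benzyloxy)-3-methoxyphenyl]-5-(1,3-dithian-2-yl)-7-methoxy-2,3-dihydro-1-benzofuran-3-yl]methanol | C1(SCCCS1)c1cc(OC)c2c(c1)[C@H](CO)[C@@H](c1ccc(OCc3ccccc3)c(OC)c1)O2 | intermediate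
22 | TBS ether of 21 | C1(SCCCS1)c1cc(OC)c2c(c1)[C@H](CO[Si](C)(C)C(C)(C)C)[C@@H](c1ccc(OCc3ccccc3)c(OC)c1)O2 | intermediate
23 | (2S,3R)-2-[4-(benzyloxy)-3-methoxyphenyl]-3-(TBS-oxymethyl)-7-methoxy-2,3-dihydro-1-benzofuran-5-carbaldehyde (formed in situ) | O=Cc1cc(OC)c2c(c1)[C@H](CO[Si](C)(C)C(C)(C)C)[C@@H](c1ccc(OCc3ccccc3)c(OC)c1)O2 | intermediate
24 | [(2S,3R)-2-[4-(benzyloxy)-3-methoxyphenyl]-3-(TBS-oxymethyl)-7-methoxy-2,3-dihydro-1-benzofuran-5-yl]methanol | OCc1cc(OC)c2c(c1)[C@H](CO[Si](C)(C)C(C)(C)C)[C@@H](c1ccc(OCc3ccccc3)c(OC)c1)O2 | intermediate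
25 | (2S,3R)-2-[4-(benzyloxy)-3-methoxyphenyl]-5-(bromomethyl)-3-(TBS-oxymethyl)-7-methoxy-2,3-dihydro-1-benzofuran | BrCc1cc(OC)c2c(c1)[C@H](CO[Si](C)(C)C(C)(C)C)[C@@H](c1ccc(OCc3ccccc3)c(OC)c1)O2 | intermediate
26 | (5R)-5-{[(1R,2S,5R)-2-isopropyl-5-methylcyclohexyl]oxy}furan-2(5H)-one | CC(C)[C@@H]1CC[C@@H](C)C[C@H]1O[C@H]1C=CC(=O)O1 | starting material
27 | 2-lithio derivative of dithiane 15 (formed in situ) | COc1cc([C@@H](O[Si](C)(C)C(C)(C)C)[C@H](CO[Si](C)(C)C(C)(C)C)c2cc(C3([Li])SCCCS3)cc(OC)c2OCc2ccc(OC)cc2)ccc1OCc1ccccc1 | intermediate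
28 | lithium enolate of the (4R,5R) conjugate adduct (formed in situ) | COc1cc([C@@H](O[Si](C)(C)C(C)(C)C)[C@H](CO[Si](C)(C)C(C)(C)C)c2cc(C3(SCCCS3)[C@H]3[C@H](O[C@@H]4C[C@H](C)CC[C@H]4C(C)C)OC(O[Li])=C3)cc(OC)c2OCc2ccc(OC)cc2)ccc1OCc1ccccc1 | intermediate
29 | (3R,4R,5R) three-component adduct: 3-(ring-A benzyl)-4-[2-(ring-B aryl)-1,3-dithian-2-yl]-5-menthyloxy lactone | COc1cc([C@@H](O[Si](C)(C)C(C)(C)C)[C@H](CO[Si](C)(C)C(C)(C)C)c2cc(C3(SCCCS3)[C@H]3[C@H](O[C@@H]4C[C@H](C)CC[C@H]4C(C)C)OC(=O)[C@@H]3Cc3cc(OC)c4c(c3)[C@H](CO[Si](C)(C)C(C)(C)C)[C@@H](c3ccc(OCc5ccccc5)c(OC)c3)O4)cc(OC)c2OCc2ccc(OC)cc2)ccc1OCc1ccccc1 | intermediate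
30 | (3R,4R,5R)-3-(ring-A benzyl)-4-(ring-B benzyl)-5-menthyloxy lactone | COc1cc([C@@H](O[Si](C)(C)C(C)(C)C)[C@H](CO[Si](C)(C)C(C)(C)C)c2cc(C[C@H]3[C@H](O[C@@H]4C[C@H](C)CC[C@H]4C(C)C)OC(=O)[C@@H]3Cc3cc(OC)c4c(c3)[C@H](CO[Si](C)(C)C(C)(C)C)[C@@H](c3ccc(OCc5ccccc5)c(OC)c3)O4)cc(OC)c2OCc2ccc(OC)cc2)ccc1OCc1ccccc1 | intermediate
31 | (2R,3R)-2-(ring-A benzyl)-3-formyl-4-(ring-B aryl)butanoic acid (formed in situ) | COc1cc([C@@H](O[Si](C)(C)C(C)(C)C)[C@H](CO[Si](C)(C)C(C)(C)C)c2cc(C[C@@H](C=O)[C@H](C(=O)O)Cc3cc(OC)c4c(c3)[C@H](CO[Si](C)(C)C(C)(C)C)[C@@H](c3ccc(OCc5ccccc5)c(OC)c3)O4)cc(OC)c2OCc2ccc(OC)cc2)ccc1OCc1ccccc1 | intermediate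
32 | (2R,3R)-2-(ring-A benzyl)-3-(hydroxymethyl)-4-(ring-B aryl)butanoic acid (formed in situ) | COc1cc([C@@H](O[Si](C)(C)C(C)(C)C)[C@H](CO[Si](C)(C)C(C)(C)C)c2cc(C[C@@H](CO)[C@H](C(=O)O)Cc3cc(OC)c4c(c3)[C@H](CO[Si](C)(C)C(C)(C)C)[C@@H](c3ccc(OCc5ccccc5)c(OC)c3)O4)cc(OC)c2OCc2ccc(OC)cc2)ccc1OCc1ccccc1 | intermediate
33 | (3R,4R)-lactone with three TBS ethers, two Bn ethers and one PMB ether | COc1cc([C@@H](O[Si](C)(C)C(C)(C)C)[C@H](CO[Si](C)(C)C(C)(C)C)c2cc(C[C@H]3COC(=O)[C@@H]3Cc3cc(OC)c4c(c3)[C@H](CO[Si](C)(C)C(C)(C)C)[C@@H](c3ccc(OCc5ccccc5)c(OC)c3)O4)cc(OC)c2OCc2ccc(OC)cc2)ccc1OCc1ccccc1 | intermediate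
34 | (3R,4R)-lactone triol with two Bn ethers and one PMB ether | COc1cc([C@@H](O)[C@H](CO)c2cc(C[C@H]3COC(=O)[C@@H]3Cc3cc(OC)c4c(c3)[C@H](CO)[C@@H](c3ccc(OCc5ccccc5)c(OC)c3)O4)cc(OC)c2OCc2ccc(OC)cc2)ccc1OCc1ccccc1 | intermediate
35 | CNP0199264.2: lactone (3R,4R), dihydrobenzofuran (2S,3R), diol chain (1S,2S) | COc1cc([C@@H](O)[C@H](CO)c2cc(C[C@H]3COC(=O)[C@@H]3Cc3cc(OC)c4c(c3)[C@H](CO)[C@@H](c3ccc(O)c(OC)c3)O4)cc(OC)c2O)ccc1O | target

**Step count**
Total: 19 steps. Longest linear sequence: 16 steps (steps 1–5, 9–14, 15–19).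

**Steps most likely to fail**

Step 15. Proton transfer may quench the enolate before alkylation, 1,2-addition may compete, and the electron-rich benzylic bromide may ionise or O-alkylate before it meets the hindered enolate. The fallback separates the two bond formations. It sets out from 15 and 26: the lithiated dithiane is added to 26 and the enolate is protonated with NH4Cl, so that the (4R,5R)-4-[2-(ring-B aryl)-1,3-dithian-2-yl]-5-menthyloxy lactone F1 is isolated. F1 is then re-enolised with LiN(SiMe3)2 in THF/DMPU at −78 °C and alkylated with 25, anti to the C4 substituent, and the route is rejoined at 29.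

Step 6. Anti selectivity at the carbinol carbon may erode through a competing chair pathway, or the α-aryl aldolate may undergo retro-aldol equilibration before silylation. The fallback keeps the enolate-face control but sets the carbinol by reagent control. It sets out from 14, taken as its mixture of C1 epimers. Selective silylation of the primary alcohol (t-BuMe2SiCl, imidazole) gives the primary mono-TBS ether F2. Oxidation of the benzylic alcohol with MnO2 (neutral, dithiane-compatible) gives the (2S)-aryl ketone F3. Corey–Bakshi–Shibata reduction with the methyl oxazaborolidine (whichever enantiomer sets C1 as S) and BH3·SMe2 should give the (1S,2S)-alcohol F4. Silylation with t-BuMe2SiOTf/2,6-lutidine rejoins the route at 15.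

Step 16. On the nickel surface, benzyl-type aryl ethers and benzylic C–O bonds may be cleaved along with the C–S bonds, or cleavage at the hindered quaternary dithiane carbon may stall. The fallback replaces surface hydrogenolysis by homolytic desulfurisation: it sets out from 29, which is heated with Bu3SnH and AIBN in toluene so that both C–S bonds are reduced by a radical chain that does not touch benzyl ethers, and comes back at 30; no new compound arises (F0).

Further compounds
F1 | step 15 | (4R,5R)-4-[2-(ring-B aryl)-1,3-dithian-2-yl]-5-[(1R,2S,5R)-menthyloxy]dihydrofuran-2(3H)-one | COc1cc([C@@H](O[Si](C)(C)C(C)(C)C)[C@H](CO[Si](C)(C)C(C)(C)C)c2cc(C3(SCCCS3)[C@H]3[C@H](O[C@@H]4C[C@H](C)CC[C@H]4C(C)C)OC(=O)C3)cc(OC)c2OCc2ccc(OC)cc2)ccc1OCc1ccccc1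
F2 | step 6 | (2S)-1-[4-(benzyloxy)-3-methoxyphenyl]-3-(TBS-oxy)-2-{5-(1,3-dithian-2-yl)-3-methoxy-2-[(4-methoxybenzyl)oxy]phenyl}propan-1-ol, C1 epimers | COc1cc(C(O)[C@H](CO[Si](C)(C)C(C)(C)C)c2cc(C3SCCCS3)cc(OC)c2OCc2ccc(OC)cc2)ccc1OCc1ccccc1
F3 | step 6 | (2S)-1-[4-(benzyloxy)-3-methoxyphenyl]-3-(TBS-oxy)-2-{5-(1,3-dithian-2-yl)-3-methoxy-2-[(4-methoxybenzyl)oxy]phenyl}propan-1-one | COc1cc(C(=O)[C@H](CO[Si](C)(C)C(C)(C)C)c2cc(C3SCCCS3)cc(OC)c2OCc2ccc(OC)cc2)ccc1OCc1ccccc1
F4 | step 6 | (1S,2S)-1-[4-(benzyloxy)-3-methoxyphenyl]-3-(TBS-oxy)-2-{5-(1,3-dithian-2-yl)-3-methoxy-2-[(4-methoxybenzyl)oxy]phenyl}propan-1-ol | COc1cc([C@@H](O)[C@H](CO[Si](C)(C)C(C)(C)C)c2cc(C3SCCCS3)cc(OC)c2OCc2ccc(OC)cc2)ccc1OCc1ccccc1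
F0 | step 16 | none | none
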